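The route rests on cutting the C2–CH3 bond of the butane chain (C1 benzylic, on the hydroxydimethoxyphenyl ring A; C2; C3 carbinol; C4). The feature used is that the C2 methyl lies anti to the C1–O1 bond: methylation of a lithium-chelated β-alkoxide ester enolate, in which ring A on C1 covers one enolate face, gives this relation. In one operation the key step forms the C2–CH3 bond and the C2 stereocentre from C1 alone. Its precursor is ethyl (R)-3-aryl-3-hydroxypropanoate with the ring A phenol silylated, made by asymmetric hydrogenation. The ester then becomes a methyl ketone, and one Evans–Tishchenko reaction sets C3 and places the ring B veratroate on O1.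

Key step: step 4

Remark: chain numbering follows the target (C1 benzylic carbon bearing O1, C2 methyl-bearing, C3 carbinol bearing O3, C4 methyl). Ring A is the 3-hydroxy-4,5-dimethoxyphenyl ring on C1, and ring B is the 3,4-dimethoxyphenyl ring of the ester. Ar stands for 3-(tert-butyldimethylsilyloxy)-4,5-dimethoxyphenyl, which is ring A with its phenol silylated. 3-Hydroxy-4,5-dimethoxybenzaldehyde is assumed to be commercially available.

Step 1
Reactants: 1 3-hydroxy-4,5-dimethoxybenzaldehyde; 2 tert-butyldimethylsilyl chloride
Product: 3 3-(tert-butyldimethylsilyloxy)-4,5-dimethoxybenzaldehyde (Ar–CHO)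
Conditions: TBSCl (1.2 equiv), imidazole (2.5 equiv), DMF, rt
Reagents that add atoms: tert-butyldimethylsilyl chloride, CC(C)(C)[Si](C)(C)Cl
Why: Imidazole-promoted O-silylation of a phenol is chemoselective beside the aldehyde and masks the acidic ring A hydroxyl, which would otherwise consume base and be O-methylated in step 4; no stereocentre is involved.

Step 2
Reactants: 3 3-(tert-butyldimethylsilyloxy)-4,5-dimethoxybenzaldehyde; 4 ethyl diazoacetate
Product: 5 ethyl 3-Ar-3-oxopropanoate
Conditions: ethyl diazoacetate (1.3 equiv), SnCl2 (10 mol%), CH2Cl2, rt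
Reagents that add atoms: ethyl diazoacetate, CCOC(=O)C=[N+]=[N-]
Why: Roskamp homologation, in which the diazo carbon adds to the SnCl2-activated aldehyde and a 1,2-hydride shift with loss of N2 turns the CHO group into the C(=O)CH2CO2Et unit, is known for aromatic aldehydes; no stereocentre is formed.

Step 3
Reactants: 5 ethyl 3-Ar-3-oxopropanoate
Product: 6 ethyl (3R)-3-Ar-3-hydroxypropanoate
Conditions: H2 (10 bar), RuCl2[(S)-BINAP] (1 mol%), EtOH, 50 °C
Reagents that add atoms: none
Why: Noyori asymmetric hydrogenation of a β-keto ester, in which the keto ester chelates divalent ruthenium and the (S)-BINAP ligand directs hydride to the ketone face that gives the (R)-aryl carbinol (the same spatial sense as (S)-3-hydroxybutanoate from acetoacetate, the descriptor being R because the aryl group outranks CH2CO2Et), while ethanol as solvent keeps the ethyl ester intact.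

Step 4
Reactants: 6 ethyl (3R)-3-Ar-3-hydroxypropanoate; 7 iodomethane
Product: 9 ethyl (2S,3R)-3-Ar-3-hydroxy-2-methylpropanoate (2,3-anti), via dilithium alkoxide enolate 8 (not isolated)
Conditions: LiN(iPr)2 (2.2 equiv), THF, −78 to −20 °C; MeI (3 equiv), DMPU, −78 to −20 °C; aq. NH4Cl
Reagents that add atoms: iodomethane, CI
Why: Fráter–Seebach alkylation: the first equivalent of LiN(iPr)2 removes the hydroxyl proton and the second the C2 proton, so that 8 is a lithium enolate tied to the neighbouring lithium alkoxide in a six-membered O–Li–O chelate, and iodomethane then reacts at the enolate carbon by SN2 displacement of iodide. This is the established anti-selective methylation of β-hydroxy ester dianions, a reaction type already applied to 3-aryl-3-hydroxypropanoates. No ring is closed; one C–C bond (C2–CH3) and one stereocentre (C2) are formed. The new centre is controlled by the carbinol carbon (C1 of the target chain), the only sp3 carbon of the chelate: with its oxygen held near the enolate plane by lithium, ring A stands over one face of the enolate and the carbinol hydrogen over the other, so iodomethane should enter from the hydrogen side and place the methyl anti to O1, which is the (2S,3R) isomer. The step needs this facial selectivity together with C- over O-methylation and monoalkylation; the rigid chelate and the size of ring A should secure the first, the soft electrophile and the low temperature the second, and the absence of excess base together with the lower acidity of the now tertiary α-position the third.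

Step 5
Reactants: 9 ethyl (2S,3R)-3-Ar-3-hydroxy-2-methylpropanoate; 10 N,O-dimethylhydroxylamine hydrochloride
Product: 11 (2S,3R)-3-Ar-3-hydroxy-N-methoxy-N,2-dimethylpropanamide
Conditions: MeNHOMe·HCl (2 equiv), iPrMgCl (5 equiv), THF, −20 to −10 °C; aq. NH4Cl
Reagents that add atoms: N,O-dimethylhydroxylamine hydrochloride, CNOC.Cl
Why: Weinreb amide formation by aminolysis of the ester with the chloromagnesium amide generated in the flask, a method that tolerates a free β-hydroxyl (present as its magnesium alkoxide), is run cold so that neither retro-aldol cleavage nor C2 epimerisation should intervene; both stereocentres are retained.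

Step 6
Reactants: 11 (2S,3R)-3-Ar-3-hydroxy-N-methoxy-N,2-dimethylpropanamide; 12 methylmagnesium bromide
Product: 14 (3S,4R)-4-Ar-4-hydroxy-3-methylbutan-2-one, via magnesium hemiaminal chelate 13 (not isolated)
Conditions: MeMgBr (3 equiv), THF, −20 to 0 °C; cold aq. NH4Cl
Reagents that add atoms: methylmagnesium bromide, C[Mg]Br
Why: Weinreb ketone synthesis: after deprotonation of the hydroxyl one methyl adds to the amide and the N-methoxy chelate 13 holds the tetrahedral adduct until the quench, so the methyl ketone should form without over-addition and, with a cold buffered work-up, without epimerisation at the α-carbon.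

Step 7
Reactants: 14 (3S,4R)-4-Ar-4-hydroxy-3-methylbutan-2-one; 15 3,4-dimethoxybenzaldehyde
Product: 17 (1R,2R,3S)-1-Ar-3-hydroxy-2-methylbutyl 3,4-dimethoxybenzoate, via samarium hemiacetal 16 (not isolated)
Conditions: 3,4-dimethoxybenzaldehyde (5 equiv), SmI2 (0.3 equiv), THF, −10 °C
Reagents that add atoms: 3,4-dimethoxybenzaldehyde, COc1ccc(C=O)cc1OC
Why: Evans–Tishchenko reduction: the trivalent samarium species formed from SmI2 and the aldehyde binds hemiacetal 16 (made from the C1 hydroxyl and the aldehyde) together with the ketone oxygen in a chair-like bicyclic transition state, and intramolecular hydride transfer from the hemiacetal carbon should set C3 anti to O1 (1,3-anti, 3S) while the oxidised hemiacetal remains on O1 as the ring B benzoate, so ester position and configuration arise together.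

Step 8
Reactants: 17 (1R,2R,3S)-1-Ar-3-hydroxy-2-methylbutyl 3,4-dimethoxybenzoate
Product: 18 (1R,2R,3S)-3-hydroxy-1-(3-hydroxy-4,5-dimethoxyphenyl)-2-methylbutyl 3,4-dimethoxybenzoate (CNP0124473.1)
Conditions: Bu4NF (1.2 equiv), AcOH (1.5 equiv), THF, 0 °C
Reagents that add atoms: none
Why: Fluoride-induced cleavage of the aryl silyl ether under acetic acid buffering protonates the ring A phenoxide as it forms, so base-induced 1,3-acyl migration from O1 to O3 and ester cleavage should be avoided; no stereocentre is touched.

Compound list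
1 | 3-hydroxy-4,5-dimethoxybenzaldehyde | COc1cc(C=O)cc(O)c1OC | starting material
2 | tert-butyldimethylsilyl chloride | CC(C)(C)[Si](C)(C)Cl | starting material
3 | 3-(tert-butyldimethylsilyloxy)-4,5-dimethoxybenzaldehyde | COc1cc(C=O)cc(O[Si](C)(C)C(C)(C)C)c1OC | intermediate
4 | ethyl diazoacetate | CCOC(=O)C=[N+]=[N-] | starting material
5 | ethyl 3-[3-(tert-butyldimethylsilyloxy)-4,5-dimethoxyphenyl]-3-oxopropanoate | CCOC(=O)CC(=O)c1cc(O[Si](C)(C)C(C)(C)C)c(OC)c(OC)c1 | intermediate
6 | ethyl (3R)-3-[3-(tert-butyldimethylsilyloxy)-4,5-dimethoxyphenyl]-3-hydroxypropanoate | O[C@@H](c1cc(O[Si](C)(C)C(C)(C)C)c(OC)c(OC)c1)CC(=O)OCC | intermediate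
7 | iodomethane | CI | starting material
8 | dilithium alkoxide enolate of 6 (six-membered O–Li–O chelate, enolate oxygen cis to the carbinol carbon; drawn with covalent O–Li bonds) | [Li]O[C@@H](c1cc(O[Si](C)(C)C(C)(C)C)c(OC)c(OC)c1)/C=C(\O[Li])OCC | intermediate
9 | ethyl (2S,3R)-3-[3-(tert-butyldimethylsilyloxy)-4,5-dimethoxyphenyl]-3-hydroxy-2-methylpropanoate (2,3-anti) | O[C@@H](c1cc(O[Si](C)(C)C(C)(C)C)c(OC)c(OC)c1)[C@H](C)C(=O)OCC | intermediate
10 | N,O-dimethylhydroxylamine hydrochloride | CNOC.Cl | starting material
11 | (2S,3R)-3-[3-(tert-butyldimethylsilyloxy)-4,5-dimethoxyphenyl]-3-hydroxy-N-methoxy-N,2-dimethylpropanamide | O[C@@H](c1cc(O[Si](C)(C)C(C)(C)C)c(OC)c(OC)c1)[C@H](C)C(=O)N(C)OC | intermediate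
12 | methylmagnesium bromide | C[Mg]Br | starting material
13 | bis(bromomagnesium) salt of the tetrahedral methyl adduct of 11 (hemiaminal carbon configuration undefined) | Br[Mg]O[C@@H](c1cc(O[Si](C)(C)C(C)(C)C)c(OC)c(OC)c1)[C@H](C)C(C)(O[Mg]Br)N(C)OC | intermediate
14 | (3S,4R)-4-[3-(tert-butyldimethylsilyloxy)-4,5-dimethoxyphenyl]-4-hydroxy-3-methylbutan-2-one | O[C@@H](c1cc(O[Si](C)(C)C(C)(C)C)c(OC)c(OC)c1)[C@H](C)C(C)=O | intermediate
15 | 3,4-dimethoxybenzaldehyde (veratraldehyde) | COc1ccc(C=O)cc1OC | starting material
16 | hemiacetal from the carbinol oxygen of 14 and aldehyde 15, held on trivalent samarium (drawn metal-free, hemiacetal carbon configuration undefined) | COc1ccc(C(O)O[C@@H](c2cc(O[Si](C)(C)C(C)(C)C)c(OC)c(OC)c2)[C@H](C)C(C)=O)cc1OC | intermediate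
17 | (1R,2R,3S)-1-[3-(tert-butyldimethylsilyloxy)-4,5-dimethoxyphenyl]-3-hydroxy-2-methylbutyl 3,4-dimethoxybenzoate | COc1ccc(C(=O)O[C@@H](c2cc(O[Si](C)(C)C(C)(C)C)c(OC)c(OC)c2)[C@H](C)[C@H](C)O)cc1OC | intermediate
18 | (1R,2R,3S)-3-hydroxy-1-(3-hydroxy-4,5-dimethoxyphenyl)-2-methylbutyl 3,4-dimethoxybenzoate (CNP0124473.1) | COc1ccc(C(=O)O[C@@H](c2cc(O)c(OC)c(OC)c2)[C@H](C)[C@H](C)O)cc1OC | target

Total step count: 8. Longest linear sequence: 8 steps (1 to 18); compounds 2, 4, 7, 10, 12 and 15 are purchased.

Steps most likely to fail

Step 4 (key step). The second deprotonation may stay incomplete, or the chelate may loosen in the presence of DMPU so that facial control of the methylation drops and C2 epimers form; O-methylation of the alkoxide on warming is a further possible loss. The fallback sets out from 3 and comes back at 14, and it makes the C1–C2 bond instead of the C2–CH3 bond. Aldehyde 3 is treated at −78 °C in THF with the (E)-crotyldiisopinocampheylborane derived from (−)-α-pinene (generated from trans-2-butene, KOtBu, n-BuLi and the B-methoxyborane, with BF3·OEt2 added, and worked up with ethanolamine to spare the aryl silyl ether). This enantiomer of the reagent should add to the Re face of the aldehyde through a chair transition state, and the E geometry fixes the anti relation, giving (1R,2R)-1-[3-(tert-butyldimethylsilyloxy)-4,5-dimethoxyphenyl]-2-methylbut-3-en-1-ol F1. Tsuji–Wacker oxidation of the terminal alkene (PdCl2, CuCl, O2, DMF–H2O, rt) should then give the methyl ketone 14.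

Step 7. The samarium aldolate of the electron-rich benzylic carbinol may fragment by retro-aldol reaction, which destroys or scrambles C1 and C2. Hydride transfer from the hemiacetal of the electron-rich aldehyde may also be slow enough for Tishchenko dimerisation of the aldehyde to consume it. The fallback sets out from 14 and comes back at 18. Hydroxyl-directed reduction with Me4NBH(OAc)3 in MeCN–AcOH at −30 °C should give the 1,3-anti diol (1R,2R,3S)-1-[3-(tert-butyldimethylsilyloxy)-4,5-dimethoxyphenyl]-2-methylbutane-1,3-diol F2. The less hindered C3 hydroxyl is silylated with TESCl and imidazole in CH2Cl2 at −20 °C to give (1R,2S,3S)-1-[3-(tert-butyldimethylsilyloxy)-4,5-dimethoxyphenyl]-2-methyl-3-(triethylsilyloxy)butan-1-ol F3. The remaining benzylic hydroxyl is acylated with 3,4-dimethoxybenzoyl chloride, DMAP and pyridine in CH2Cl2 to give (1R,2S,3S)-1-[3-(tert-butyldimethylsilyloxy)-4,5-dimethoxyphenyl]-2-methyl-3-(triethylsilyloxy)butyl 3,4-dimethoxybenzoate F4. Both silyl groups are then removed with Bu4NF buffered by AcOH in THF (0 °C to rt), which leads directly to 18.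

Step 2. The electron-rich aldehyde may add the diazo ester only slowly, and aryl migration in place of hydride migration would divert material to the 2-aryl-3-hydroxyacrylate, while the diazo ester decomposes in the meantime. The fallback sets out from 3 and comes back at 5. The lithium enolate of ethyl acetate (LiN(iPr)2, EtOAc, THF, −78 °C) is added to aldehyde 3 to give racemic ethyl 3-[3-(tert-butyldimethylsilyloxy)-4,5-dimethoxyphenyl]-3-hydroxypropanoate F5. Oxidation of this benzylic alcohol with Dess–Martin periodinane (CH2Cl2, NaHCO3, rt) or MnO2 should give the β-keto ester 5.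

Further compounds
F1 | step 4 | (1R,2R)-1-[3-(tert-butyldimethylsilyloxy)-4,5-dimethoxyphenyl]-2-methylbut-3-en-1-ol | O[C@@H](c1cc(O[Si](C)(C)C(C)(C)C)c(OC)c(OC)c1)[C@H](C)C=C
F2 | step 7 | (1R,2R,3S)-1-[3-(tert-butyldimethylsilyloxy)-4,5-dimethoxyphenyl]-2-methylbutane-1,3-diol | O[C@@H](c1cc(O[Si](C)(C)C(C)(C)C)c(OC)c(OC)c1)[C@H](C)[C@H](C)O
F3 | step 7 | (1R,2S,3S)-1-[3-(tert-butyldimethylsilyloxy)-4,5-dimethoxyphenyl]-2-methyl-3-(triethylsilyloxy)butan-1-ol | O[C@@H](c1cc(O[Si](C)(C)C(C)(C)C)c(OC)c(OC)c1)[C@H](C)[C@H](C)O[Si](CC)(CC)CC
F4 | step 7 | (1R,2S,3S)-1-[3-(tert-butyldimethylsilyloxy)-4,5-dimethoxyphenyl]-2-methyl-3-(triethylsilyloxy)butyl 3,4-dimethoxybenzoate | COc1ccc(C(=O)O[C@@H](c2cc(O[Si](C)(C)C(C)(C)C)c(OC)c(OC)c2)[C@H](C)[C@H](C)O[Si](CC)(CC)CC)cc1OC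
F5 | step 2 | ethyl 3-[3-(tert-butyldimethylsilyloxy)-4,5-dimethoxyphenyl]-3-hydroxypropanoate (racemic) | CCOC(=O)CC(O)c1cc(O[Si](C)(C)C(C)(C)C)c(OC)c(OC)c1
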